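The six-membered ring (C1, C10–C14; briarane numbering) is closed by an aluminium-promoted intramolecular carbonyl-ene reaction of an acyclic 2-acetyl-hex-5-enal: the C14 aldehyde is attacked by the C13 terminus of a C12=C13 vinyl group while H-11 migrates to oxygen. One operation forms C13–C14, sets C14 and delivers the C11=C12 olefin that later becomes the 11,12-epoxide; it exploits the 1,3-relation of O-14 to C12 in this ring. The precursor carries the C1/C10/C11 triad, built on a temporary butyrolactone. The ten-membered ring follows by nickel-catalysed enyne–aldehyde coupling, epoxide-triggered lactonisation and ring-closing metathesis.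

Key step: step 10

Remark: carbons carry briarane numbers (C1 quaternary ring-fusion carbon with Me-15, C2–C9 ten-membered ring, C10 ring-fusion CH, C11–C14 six-membered ring, C17/C18/C19 lactone); (R)-4-methyloxolan-2-one is assumed to be purchasable.

**Route**

Step 1
Reactants: 1 (4R)-4-methyloxolan-2-one; 2 tert-butyl bromoacetate
Product: 3 tert-butyl 2-[(3R,4R)-4-methyl-2-oxooxolan-3-yl]acetate
Conditions: LiN(i-Pr)2, THF, −78 °C; then 2, DMPU, −78 to −40 °C
Reagents that add atoms: none
Why: Alkylation of the butyrolactone lithium enolate, in which the electrophile enters trans to the ring methyl group (C11) and so sets C10.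

Step 2
Reactants: 3
Product: 5 (4R)-4-[(2R)-1-hydroxypropan-2-yl]oxolan-2-one, via diol tert-butyl ester 4 (not isolated)
Conditions: LiBH4, THF, 0 °C to rt; then CF3CO2H, CH2Cl2, rt
Reagents that add atoms: none
Why: LiBH4 reduces the lactone but not the tert-butyl ester, and acidolysis of that ester lets the C9 hydroxyl close the five-membered lactone on C2 in preference to the six-membered alternative, with no stereocentre touched.

Step 3
Reactants: 5
Product: 6 (2R)-2-[(3R)-5-oxooxolan-3-yl]propanal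
Conditions: Dess–Martin periodinane, NaHCO3, CH2Cl2, 0 °C
Reagents that add atoms: none
Why: Buffered Dess–Martin oxidation of the primary alcohol should give the C12 aldehyde without epimerising C11.

Step 4
Reactants: 6
Product: 7 (4R)-4-[(2S)-but-3-en-2-yl]oxolan-2-one
Conditions: Ph3PCH3Br, KN(SiMe3)2, THF, −78 to 0 °C
Reagents that add atoms: methyltriphenylphosphonium bromide, C[P+](c1ccccc1)(c1ccccc1)c1ccccc1.[Br-]
Why: Wittig methylenation adds C13 and creates the C12=C13 vinyl group that serves as the ene component.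

Step 5
Reactants: 7
Product: 8 (3S,4S)-4-[(2S)-but-3-en-2-yl]-3-methyloxolan-2-one
Conditions: LiN(i-Pr)2, THF, −78 °C; MeI
Reagents that add atoms: iodomethane, CI
Why: Lactone enolate methylation installs Me-15 (the C1 configuration formed here is erased in step 6).

Step 6
Reactants: 8
Product: 10 (3R,4S)-4-[(2S)-but-3-en-2-yl]-3-(dimethoxymethyl)-3-methyloxolan-2-one, via silyl ketene acetal 9 (not isolated)
Conditions: LiN(i-Pr)2, THF, −78 °C; Me3SiCl; then HC(OMe)3, Me3SiOTf (cat.), CH2Cl2, −78 °C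
Reagents that add atoms: trimethyl orthoformate, COC(OC)OC; chlorotrimethylsilane, C[Si](C)(C)Cl (silicon in 9 only)
Why: Mukaiyama-type alkylation of the tetrasubstituted silyl ketene acetal by the dimethoxycarbenium ion, which attacks anti to the C10 substituent of the five-membered ring and sets the quaternary C1 with C14 trans to C11.

Step 7
Reactants: 10
Product: 11 (3R,4S,5S)-3-(dimethoxymethyl)-4-(hydroxymethyl)-3,5-dimethylhept-6-en-2-one
Conditions: MeLi (1.1 equiv), Et2O, −78 °C; then H2O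
Reagents that add atoms: methyllithium, [Li]C
Why: Single addition of MeLi to the hindered lactone (the lithium hemiketal resists a second addition) gives the C2 methyl ketone and frees the C9 hydroxyl, while the acetal is inert.

Step 8
Reactants: 11
Product: 12 (3R,4S,5S)-4-{[tert-butyl(diphenyl)silyl]oxymethyl}-3-(dimethoxymethyl)-3,5-dimethylhept-6-en-2-one
Conditions: t-BuPh2SiCl, imidazole, DMF, rt
Reagents that add atoms: tert-butyl(chloro)diphenylsilane, CC(C)(C)[Si](Cl)(c1ccccc1)c1ccccc1
Why: Silylation of the primary C9 hydroxyl prevents lactol formation with the C14 aldehyde, which would tether O-14 to C9 on the wrong face.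

Step 9
Reactants: 12
Product: 13 (2R,3S,4S)-2-acetyl-3-{[tert-butyl(diphenyl)silyl]oxymethyl}-2,4-dimethylhex-5-enal
Conditions: CF3CO2H, H2O, CHCl3, 0 °C
Reagents that add atoms: water, O
Why: Acid hydrolysis of the dimethyl acetal liberates the non-enolisable C14 aldehyde and the primary silyl ether should survive.

Step 10
Reactants: 13
Product: 14 1-[(1R,2S,6S)-2-{[tert-butyl(diphenyl)silyl]oxymethyl}-6-hydroxy-1,3-dimethylcyclohex-3-en-1-yl]ethan-1-one
Conditions: Me2AlCl (2.2 equiv), CH2Cl2, −78 to −20 °C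
Reagents that add atoms: none
Why: Me2AlCl binds the C14 aldehyde and the C2 ketone oxygen of the 2-acyl aldehyde as a chelate, the C13 terminus of the vinyl group adds to C14, and H-11 passes to the aluminium-bound oxygen (concerted ene reaction, or zwitterion followed by 1,5-proton shift), which leaves the C11=C12 olefin and the C14 alkoxide. The closest known reaction type is the alkylaluminium-halide-promoted carbonyl-ene (Prins-type) cyclisation of 5-hexenals to cyclohex-3-en-1-ols. The six-membered ring (C1, C14, C13, C12, C11, C10) closes in a 6-endo mode with respect to the olefin, both olefinic carbons ending in the ring, through a boat-like transition state in which O-14 and H-11 bridge C14 and C11. C14 is the only new stereocentre: the hydrogen transfer demands O-14 and H-11 on the same ring face, so the (11S) centre (H-11 anti to C9) relays its configuration to C14 (O-14 anti to Me-15 and C9), and the chelate, possible only with the C2 carbonyl gauche to O-14, supports the same transition state; C1 and C10 are already fixed. The step needs aldehyde over ketone selectivity, secured by the far higher enophilicity of the aldehyde, and proton loss from C11 instead of C13 or chloride capture at C12, secured by the reach of the alkoxide to H-11 only and by Me2AlCl acting as a proton scavenger.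

Step 11
Reactants: 14
Product: 15 (1S,5S,6R)-6-acetyl-5-{[tert-butyl(diphenyl)silyl]oxymethyl}-4,6-dimethylcyclohex-3-en-1-yl acetate
Conditions: Ac2O, DMAP, pyridine, rt
Reagents that add atoms: acetic anhydride, CC(=O)OC(C)=O
Why: DMAP-catalysed acetylation installs the final C14 acetate and removes the C14 hydroxyl, which would otherwise misdirect the reduction in step 13.

Step 12
Reactants: 15; 16 methacrolein
Product: 17 (1S,5S,6R)-5-{[tert-butyl(diphenyl)silyl]oxymethyl}-6-[(3R)-3-hydroxy-4-methylpent-4-enoyl]-4,6-dimethylcyclohex-3-en-1-yl acetate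
Conditions: (−)-Ipc2BCl, Et3N, Et2O, −78 to 0 °C; then 16, −78 °C; H2O2, pH 7 buffer, MeOH
Reagents that add atoms: none
Why: Boron aldol reaction of the methyl ketone, which can enolise only toward C3 because C1 is quaternary; the isopinocampheyl ligands are chosen to direct re-face attack on methacrolein and so set (4R).

Step 13
Reactants: 17
Product: 18 (1S,5S,6S)-5-{[tert-butyl(diphenyl)silyl]oxymethyl}-6-[(1R,3R)-1,3-dihydroxy-4-methylpent-4-en-1-yl]-4,6-dimethylcyclohex-3-en-1-yl acetate
Conditions: Me4NBH(OAc)3, AcOH, MeCN, −30 °C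
Reagents that add atoms: none
Why: Evans–Saksena reduction, in which hydride is delivered intramolecularly from the boron bound to the C4 hydroxyl and gives the 1,3-anti diol, setting (2R).

Step 14
Reactants: 18
Product: 19 (1R,3R)-1-[(1R,2S,6S)-6-acetoxy-2-{[tert-butyl(diphenyl)silyl]oxymethyl}-1,3-dimethylcyclohex-3-en-1-yl]-4-methylpent-4-ene-1,3-diyl diacetate
Conditions: Ac2O, DMAP, Et3N, CH2Cl2, rt
Reagents that add atoms: acetic anhydride, CC(=O)OC(C)=O
Why: Double acetylation installs the final C2 and C4 acetates.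

Step 15
Reactants: 19
Product: 20 (1R,3R)-1-[(1R,2S,6S)-6-acetoxy-2-(hydroxymethyl)-1,3-dimethylcyclohex-3-en-1-yl]-4-methylpent-4-ene-1,3-diyl diacetate
Conditions: HF·pyridine, pyridine, THF, 0 °C to rt
Reagents that add atoms: none
Why: Fluoride cleavage of the primary silyl ether under buffered conditions that leave the three acetates in place.

Step 16
Reactants: 20
Product: 21 (1R,3R)-1-[(1R,2S,6S)-6-acetoxy-2-formyl-1,3-dimethylcyclohex-3-en-1-yl]-4-methylpent-4-ene-1,3-diyl diacetate
Conditions: Dess–Martin periodinane, NaHCO3, CH2Cl2, 0 °C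
Reagents that add atoms: none
Why: Buffered oxidation gives the C9 aldehyde, whose C10 centre keeps its more stable equatorial formyl arrangement.

Step 17
Reactants: 22 but-3-yn-1-ol; 23 vinyl bromide
Product: 24 hex-5-en-3-yn-1-ol
Conditions: PdCl2(PPh3)2 (cat.), CuI (cat.), Et2NH, THF, 0 °C to rt
Reagents that add atoms: none
Why: Sonogashira coupling of the terminal alkyne with the vinyl halide gives the conjugated enyne.

Step 18
Reactants: 24
Product: 25 hex-5-en-3-ynoic acid
Conditions: CrO3, H2SO4, H2O, acetone, 0 °C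
Reagents that add atoms: water, O
Why: Jones oxidation of a homopropargylic alcohol to the alk-3-ynoic acid proceeds under acidic conditions that do not isomerise the alkyne to an allene.

Step 19
Reactants: 25; 26 (4R)-4-benzyloxazolidin-2-one
Product: 28 (4R)-4-benzyl-3-(hex-5-en-3-ynoyl)oxazolidin-2-one, via hex-5-en-3-ynoyl chloride 27 (not isolated)
Conditions: (COCl)2, DMF (cat.), CH2Cl2, 0 °C; then 26, n-BuLi, THF, −78 °C
Reagents that add atoms: oxalyl chloride, O=C(Cl)C(=O)Cl (chlorine in 27 only)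
Why: N-Acylation of the lithiated oxazolidinone by the acid chloride at low temperature, with no amine base present that could isomerise the alkynoyl group.

Step 20
Reactants: 28
Product: 29 (4R)-4-benzyl-3-[(2R)-2-methylhex-5-en-3-ynoyl]oxazolidin-2-one
Conditions: NaN(SiMe3)2, THF, −78 °C; MeI
Reagents that add atoms: iodomethane, CI
Why: Evans alkylation of the chelated Z-enolate, in which MeI approaches the face opposite the benzyl group and sets (17R).

Step 21
Reactants: 29
Product: 30 (2R)-N-methoxy-N,2-dimethylhex-5-en-3-ynamide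
Conditions: MeNHOMe·HCl, AlMe3, CH2Cl2, 0 °C
Reagents that add atoms: N,O-dimethylhydroxylamine hydrochloride, CNOC.Cl
Why: Aluminium amide transamination releases the auxiliary under non-basic conditions and gives an amide whose C17 centre is configurationally robust and whose carbonyl is not acylating toward the later C9 hydroxyl.

Step 22
Reactants: 21; 30
Product: 31 (2R,3E)-3-{(R)-hydroxy[(1S,5S,6R)-5-acetoxy-6-((1R,3R)-1,3-diacetoxy-4-methylpent-4-en-1-yl)-2,6-dimethylcyclohex-2-en-1-yl]methyl}-N-methoxy-N,2-dimethylhexa-3,5-dienamide (9R carbinol, E C7=C8)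
Conditions: Ni(cod)2 (10 mol%), P(c-C5H9)3 (20 mol%), Et3B, EtOAc, rt
Reagents that add atoms: none
Why: Nickel-catalysed reductive coupling of an aldehyde with a 1,3-enyne, which forms the C8–C9 bond at the alkyne carbon remote from the olefin by syn addition (E C7=C8); Felkin–Anh addition anti to the quaternary C1 should set (9R).

Step 23
Reactants: 31
Product: 33 the 8-hydroxy-19,7-lactone with free 9-OH, 11β,12β-epoxide, C7 vinyl and C4 isopropenyl groups (stereochemistry as in the SMILES), via bis-epoxide 32 (not isolated)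
Conditions: VO(acac)2 (10 mol%), t-BuOOH, CH2Cl2, 0 °C to rt; then pyridinium p-toluenesulfonate, H2O, CH2Cl2, rt
Reagents that add atoms: tert-butyl hydroperoxide, CC(C)(C)OO; water, O
Why: Hydroxyl-directed vanadium epoxidation from the C9 carbinol gives the erythro 7,8-epoxide (A(1,2) strain model) and the ring epoxide on the face that carries C9; the amide oxygen then opens the vinyl epoxide at C7 in a 5-exo mode with inversion, and hydrolysis of the iminium lactone leaves the lactone with 8-OH cis to C6.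

Step 24
Reactants: 33
Product: 34 the 9-O-acetate of 33 (2,4,9,14-tetraacetate, seco-C5/C6)
Conditions: Ac2O, DMAP, pyridine, 0 °C to rt
Reagents that add atoms: acetic anhydride, CC(=O)OC(C)=O
Why: The secondary C9 hydroxyl is acetylated while the tertiary C8 hydroxyl should remain free.

Step 25
Reactants: 34
Product: 35 target CNP0215170.2
Conditions: second-generation Hoveyda–Grubbs catalyst (10 mol%), toluene (1 mM), 80 °C
Reagents that add atoms: none
Why: Ring-closing metathesis of the C7 vinyl and C4 isopropenyl groups forms the trisubstituted C5=C6 olefin, whose cis ring geometry is enforced by the ten-membered ring that is preorganised by the trans-fused cyclohexane and lactone.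

**Compound list**

1 | (4R)-4-methyloxolan-2-one | O=C1C[C@@H](C)CO1 | starting material
2 | tert-butyl bromoacetate | BrCC(=O)OC(C)(C)C | starting material
3 | tert-butyl 2-[(3R,4R)-4-methyl-2-oxooxolan-3-yl]acetate | O=C1[C@H](CC(=O)OC(C)(C)C)[C@@H](C)CO1 | intermediate
4 | tert-butyl (3R,4R)-5-hydroxy-3-(hydroxymethyl)-4-methylpentanoate | CC(C)(C)OC(=O)C[C@@H](CO)[C@@H](C)CO | intermediate
5 | (4R)-4-[(2R)-1-hydroxypropan-2-yl]oxolan-2-one | O=C1C[C@H]([C@@H](C)CO)CO1 | intermediate
6 | (2R)-2-[(3R)-5-oxooxolan-3-yl]propanal | O=C1C[C@H]([C@@H](C)C=O)CO1 | intermediate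
7 | (4R)-4-[(2S)-but-3-en-2-yl]oxolan-2-one | O=C1C[C@H]([C@@H](C)C=C)CO1 | intermediate
8 | (3S,4S)-4-[(2S)-but-3-en-2-yl]-3-methyloxolan-2-one | O=C1[C@@H](C)[C@H]([C@@H](C)C=C)CO1 | intermediate
9 | {[(4S)-4-[(2S)-but-3-en-2-yl]-3-methyl-4,5-dihydrofuran-2-yl]oxy}trimethylsilane | C[Si](C)(C)OC1=C(C)[C@H]([C@@H](C)C=C)CO1 | intermediate
10 | (3R,4S)-4-[(2S)-but-3-en-2-yl]-3-(dimethoxymethyl)-3-methyloxolan-2-one | O=C1[C@@](C)(C(OC)OC)[C@H]([C@@H](C)C=C)CO1 | intermediate
11 | (3R,4S,5S)-3-(dimethoxymethyl)-4-(hydroxymethyl)-3,5-dimethylhept-6-en-2-one | CC(=O)[C@@](C)(C(OC)OC)[C@@H](CO)[C@@H](C)C=C | intermediate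
12 | (3R,4S,5S)-4-{[tert-butyl(diphenyl)silyl]oxymethyl}-3-(dimethoxymethyl)-3,5-dimethylhept-6-en-2-one | CC(=O)[C@@](C)(C(OC)OC)[C@@H](CO[Si](c1ccccc1)(c1ccccc1)C(C)(C)C)[C@@H](C)C=C | intermediate
13 | (2R,3S,4S)-2-acetyl-3-{[tert-butyl(diphenyl)silyl]oxymethyl}-2,4-dimethylhex-5-enal | CC(=O)[C@@](C)(C=O)[C@@H](CO[Si](c1ccccc1)(c1ccccc1)C(C)(C)C)[C@@H](C)C=C | intermediate
14 | 1-[(1R,2S,6S)-2-{[tert-butyl(diphenyl)silyl]oxymethyl}-6-hydroxy-1,3-dimethylcyclohex-3-en-1-yl]ethan-1-one | O[C@H]1CC=C(C)[C@H](CO[Si](c2ccccc2)(c2ccccc2)C(C)(C)C)[C@@]1(C)C(C)=O | intermediate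
15 | (1S,5S,6R)-6-acetyl-5-{[tert-butyl(diphenyl)silyl]oxymethyl}-4,6-dimethylcyclohex-3-en-1-yl acetate | CC(=O)O[C@H]1CC=C(C)[C@H](CO[Si](c2ccccc2)(c2ccccc2)C(C)(C)C)[C@@]1(C)C(C)=O | intermediate
16 | methacrolein (2-methylprop-2-enal) | CC(=C)C=O | starting material
17 | (1S,5S,6R)-5-{[tert-butyl(diphenyl)silyl]oxymethyl}-6-[(3R)-3-hydroxy-4-methylpent-4-enoyl]-4,6-dimethylcyclohex-3-en-1-yl acetate | CC(=O)O[C@H]1CC=C(C)[C@H](CO[Si](c2ccccc2)(c2ccccc2)C(C)(C)C)[C@@]1(C)C(=O)C[C@@H](O)C(C)=C | intermediate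
18 | (1S,5S,6S)-5-{[tert-butyl(diphenyl)silyl]oxymethyl}-6-[(1R,3R)-1,3-dihydroxy-4-methylpent-4-en-1-yl]-4,6-dimethylcyclohex-3-en-1-yl acetate | CC(=O)O[C@H]1CC=C(C)[C@H](CO[Si](c2ccccc2)(c2ccccc2)C(C)(C)C)[C@@]1(C)[C@H](O)C[C@@H](O)C(C)=C | intermediate
19 | (1R,3R)-1-[(1R,2S,6S)-6-acetoxy-2-{[tert-butyl(diphenyl)silyl]oxymethyl}-1,3-dimethylcyclohex-3-en-1-yl]-4-methylpent-4-ene-1,3-diyl diacetate | CC(=O)O[C@H]1CC=C(C)[C@H](CO[Si](c2ccccc2)(c2ccccc2)C(C)(C)C)[C@@]1(C)[C@H](OC(C)=O)C[C@@H](OC(C)=O)C(C)=C | intermediate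
20 | (1R,3R)-1-[(1R,2S,6S)-6-acetoxy-2-(hydroxymethyl)-1,3-dimethylcyclohex-3-en-1-yl]-4-methylpent-4-ene-1,3-diyl diacetate | CC(=O)O[C@H]1CC=C(C)[C@H](CO)[C@@]1(C)[C@H](OC(C)=O)C[C@@H](OC(C)=O)C(C)=C | intermediate
21 | (1R,3R)-1-[(1R,2S,6S)-6-acetoxy-2-formyl-1,3-dimethylcyclohex-3-en-1-yl]-4-methylpent-4-ene-1,3-diyl diacetate | CC(=O)O[C@H]1CC=C(C)[C@H](C=O)[C@@]1(C)[C@H](OC(C)=O)C[C@@H](OC(C)=O)C(C)=C | intermediate
22 | but-3-yn-1-ol | C#CCCO | starting material
23 | vinyl bromide (bromoethene) | C=CBr | starting material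
24 | hex-5-en-3-yn-1-ol | C=CC#CCCO | intermediate
25 | hex-5-en-3-ynoic acid | C=CC#CCC(=O)O | intermediate
26 | (4R)-4-benzyloxazolidin-2-one | O=C1N[C@H](Cc2ccccc2)CO1 | starting material
27 | hex-5-en-3-ynoyl chloride | C=CC#CCC(=O)Cl | intermediate
28 | (4R)-4-benzyl-3-(hex-5-en-3-ynoyl)oxazolidin-2-one | C=CC#CCC(=O)N1[C@H](Cc2ccccc2)COC1=O | intermediate
29 | (4R)-4-benzyl-3-[(2R)-2-methylhex-5-en-3-ynoyl]oxazolidin-2-one | C=CC#C[C@@H](C)C(=O)N1[C@H](Cc2ccccc2)COC1=O | intermediate
30 | (2R)-N-methoxy-N,2-dimethylhex-5-en-3-ynamide | C=CC#C[C@@H](C)C(=O)N(C)OC | intermediate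
31 | (9R,7E,17R)-dienol: C9 carbinol of 21 bonded to C8 of the C7=C8–C6=CH2 diene, C8 carrying the (R)-CH(CH3)C(O)N(OMe)Me group | CC(=O)O[C@H]1CC=C(C)[C@H]([C@@H](O)/C(=C/C=C)[C@@H](C)C(=O)N(C)OC)[C@@]1(C)[C@H](OC(C)=O)C[C@@H](OC(C)=O)C(C)=C | intermediate
32 | 7,8:11,12-bis-epoxide of 31 (7,8-epoxide erythro to 9-OH; ring epoxide on the C9 face) | CC(=O)O[C@H]1C[C@@H]2O[C@]2(C)[C@H]([C@@H](O)[C@]2(O[C@@H]2C=C)[C@@H](C)C(=O)N(C)OC)[C@@]1(C)[C@H](OC(C)=O)C[C@@H](OC(C)=O)C(C)=C | intermediate
33 | 8-hydroxy-19,7-lactone with free 9-OH, 11β,12β-epoxide, C7 vinyl and C4 isopropenyl groups | CC(=O)O[C@H]1C[C@@H]2O[C@]2(C)[C@H]([C@@H](O)[C@@]2(O)[C@H](C=C)OC(=O)[C@@H]2C)[C@@]1(C)[C@H](OC(C)=O)C[C@@H](OC(C)=O)C(C)=C | intermediate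
34 | 9-O-acetate of 33 (2,4,9,14-tetraacetate, seco-C5/C6) | CC(=O)O[C@H]1C[C@@H]2O[C@]2(C)[C@H]([C@@H](OC(C)=O)[C@@]2(O)[C@H](C=C)OC(=O)[C@@H]2C)[C@@]1(C)[C@H](OC(C)=O)C[C@@H](OC(C)=O)C(C)=C | intermediate
35 | CNP0215170.2 (2,4,9,14-tetraacetoxy-8-hydroxy-11,12-epoxybriar-5-en-18,7-olide; 1S,2R,4R,5Z,7S,8S,9R,10S,11R,12S,14S,17R) | CC(=O)O[C@H]1C[C@@H]2O[C@]2(C)[C@@H]2[C@@H](OC(C)=O)[C@@]3(O)[C@H](/C=C(/C)[C@H](OC(C)=O)C[C@@H](OC(C)=O)[C@@]12C)OC(=O)[C@@H]3C | target

**Count and risks**

Total step count: 25. Longest linear sequence: 20 steps (steps 1–16 and 22–25).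

Steps most likely to fail:

1. Step 25. The ruthenium carbene may fail to engage the hindered 1,1-disubstituted olefin, so that the vinyl group dimerises or oligomerises instead of closing the ten-membered ring. The fallback closes the macrocycle before the lactone is annulated. It sets out from 31: ring-closing metathesis with the second-generation Hoveyda–Grubbs catalyst on the more reactive diene terminus should give the macrocyclic (5Z,7E)-dienol F1. VO(acac)2 and t-BuOOH then give the macrocyclic bis-epoxide F2, and pyridinium p-toluenesulfonate in wet CH2Cl2 triggers the transannular amide opening at C7 to the 9-O-deacetyl lactone F3. Ac2O, DMAP and pyridine acetylate C9, and the route comes back at 35.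

2. Step 10. The C12 cation may be captured by chloride or lose a proton toward C13, and facial control at C14 may be lost if the hydrogen transfer is not concerted.

3. Step 23. The hydroxyl-directed epoxidation of the ring olefin from the secondary C9 carbinol may show poor facial selectivity, and the ring epoxide may open during the acid-triggered lactonisation. The fallback installs the ring epoxide earlier, from the freely rotating primary alcohol. It sets out from 20: VO(acac)2 and t-BuOOH should give the epoxy alcohol F4, buffered Dess–Martin oxidation the epoxy aldehyde F5, and the nickel-catalysed coupling with 30 (Ni(cod)2, P(c-C5H9)3, Et3B) the epoxy dienol F6. A single allylic epoxidation with VO(acac)2 and t-BuOOH then gives 32, where the route comes back before the lactonisation to 33.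

Further compounds

F1 | step 25 | macrocyclic (5Z,7E)-dienol with 9-OH and the (17R)-amide side chain on C8 | CC(=O)O[C@H]1CC=C(C)[C@@H]2[C@@H](O)/C(=C/C=C(/C)[C@H](OC(C)=O)C[C@@H](OC(C)=O)[C@@]12C)[C@@H](C)C(=O)N(C)OC
F2 | step 25 | 7,8:11,12-bis-epoxide of F1 | CC(=O)O[C@H]1C[C@@H]2O[C@]2(C)[C@@H]2[C@@H](O)[C@]3(O[C@@H]3/C=C(/C)[C@H](OC(C)=O)C[C@@H](OC(C)=O)[C@@]12C)[C@@H](C)C(=O)N(C)OC
F3 | step 25 | 9-O-deacetyl 35 | CC(=O)O[C@H]1C[C@@H]2O[C@]2(C)[C@@H]2[C@@H](O)[C@@]3(O)[C@H](/C=C(/C)[C@H](OC(C)=O)C[C@@H](OC(C)=O)[C@@]12C)OC(=O)[C@@H]3C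
F4 | step 23 | 11β,12β-epoxide of 20 | CC(=O)O[C@H]1C[C@@H]2O[C@]2(C)[C@H](CO)[C@@]1(C)[C@H](OC(C)=O)C[C@@H](OC(C)=O)C(C)=C
F5 | step 23 | 11β,12β-epoxide of 21 | CC(=O)O[C@H]1C[C@@H]2O[C@]2(C)[C@H](C=O)[C@@]1(C)[C@H](OC(C)=O)C[C@@H](OC(C)=O)C(C)=C
F6 | step 23 | 11β,12β-epoxide of 31 | CC(=O)O[C@H]1C[C@@H]2O[C@]2(C)[C@H]([C@@H](O)/C(=C/C=C)[C@@H](C)C(=O)N(C)OC)[C@@]1(C)[C@H](OC(C)=O)C[C@@H](OC(C)=O)C(C)=C
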